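## Retrosynthetic overview

1. The target is reached from the C9,C11-diol by one bis-propanoylation. The C21 acetate is put on early, so the three esters never have to be told apart.
2. C8–C9: substrate-controlled vinylogous Mukaiyama aldol of the ring A silyl dienol ether onto a C9 aldehyde (Felkin–Anh plus 1,3-anti). C10–C11: catalytic anti-selective Mukaiyama aldol of a propanal enol silane onto a C11 enal.
3. C13–C14 and C20–C21: two catalyst-controlled vinylogous Mukaiyama aldol reactions of silyl dienol ethers of the ring B pyranone (the new reaction). The first, with propanal, sets the first stereocenters; the second, with 3-ethoxymethacrolein and then acid, gives the E-enal.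
4. Rings: ring A and ring B are the same achiral building block, 2,6-diethyl-3,5-dimethyl-4H-pyran-4-one, made first in one condensation from one ketone and two molecules of acid. No ring is formed later; ring B is elaborated first and ring A is attached last.

## Assumptions and labels

- Labels: ring A is the pyranone with the free ethyl group, ring B the central pyranone. C8 (on ring A), C9, C10, C11, C12=C13, C14 (on ring B) run along the linking chain; C20 (on ring B) and C21 (acetoxy carbon) are in the side chain. The target SMILES reads as 8R,9R,10R,11R,12E,14S,20S,21S.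
- The pyranone building block is made in step 1 and not bought.
- Catalyst A is an enantiopure imidodiphosphorimidate Brønsted acid built from two 3,3'-diaryl-1,1'-bi-2-naphthol units with N-trifluoromethylsulfonyl groups (aryl = 3,5-bis(trifluoromethyl)phenyl as the start of the screen). Catalyst B is an acid of the same family with the wider aryl walls that give anti aldols with propanal enol silanes. Both are silylated in the flask by the silyl nucleophile.
- Catalyst A is used in steps 3 and 6 as the enantiomer that delivers the drawn configuration, checked in the first run. The sense of induction of catalyst B is tested with either enantiomer; if the first run shows the opposite sense to that drawn, the mirror-image acid is used.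

## Route

Step 1
Reactants: 1 pentan-3-one; 2 propanoic acid
Product: 3 2,6-diethyl-3,5-dimethyl-4H-pyran-4-one
Conditions: 2 (2.2 equiv), polyphosphoric acid, 100 °C
Reagents that add atoms: propanoic acid (the second equivalent), CCC(=O)O
Why: Polyphosphoric acid activates propanoic acid as a mixed anhydride that C-acylates the ketone once at each α-carbon, so one ketone takes up two molecules of acid, and the tricarbonyl chain cyclodehydrates in the same pot to the symmetrical 4-pyranone with loss of three molecules of water in all (acylation–cyclodehydration pyranone synthesis); no stereocenter is formed.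

Step 2
Reactants: 3 2,6-diethyl-3,5-dimethyl-4H-pyran-4-one
Product: 4 triethyl{[(2Z)-6-ethyl-2-ethylidene-3,5-dimethyl-2H-pyran-4-yl]oxy}silane
Conditions: LiN(SiMe3)2, THF, −78 °C; Et3SiCl, −78 to 0 °C; pentane, filter
Reagents that add atoms: chlorotriethylsilane, CC[Si](Cl)(CC)CC
Why: Lateral (vinylogous) deprotonation of a 2-alkyl-4-pyranone and O-silylation of the extended lithium enolate give the silyl dienol ether, with the ethylidene methyl syn to the ring oxygen (Z) because the other geometry suffers allylic 1,3-strain against the neighbouring ring methyl; no stereocenter is formed.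

Step 3
Reactants: 4 triethyl{[(2Z)-6-ethyl-2-ethylidene-3,5-dimethyl-2H-pyran-4-yl]oxy}silane; 5 propanal
Product: 7 2-ethyl-6-[(2S,3S)-3-hydroxypentan-2-yl]-3,5-dimethyl-4H-pyran-4-one, via triethylsilyl ether 6 (not isolated)
Conditions: catalyst A (3 mol%; the enantiomer that gives (2S,3S)-7), toluene, −60 °C; then 1 M HCl, THF, 0 °C
Reagents that add atoms: none
Why: Proposed new method: the silylated imidodiphosphorimidate passes Et3Si+ to propanal inside its chiral pocket, the Z-dienol silane 4 (which regains aromaticity as a 4-silyloxypyrylium ion on C–C bond formation, the driving force) attacks the Re face of the bound aldehyde through an open antiperiplanar transition state with the aldehyde ethyl group on the ring-oxygen side, away from the neighbouring ring methyl, giving the anti (20S,21S) adduct, and the 4-silyloxypyrylium ion pair then hands its silyl group to the next aldehyde to turn the catalyst over; the closest known reaction type is the silylium-based asymmetric counteranion-directed Mukaiyama aldol reaction of silyl ketene acetals and aldehyde enol silanes under imidodiphosphorimidate catalysis, which has not been shown for a vinylogous 4-pyranone donor.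

Step 4
Reactants: 7 2-ethyl-6-[(2S,3S)-3-hydroxypentan-2-yl]-3,5-dimethyl-4H-pyran-4-one
Product: 8 (2S,3S)-2-(6-ethyl-3,5-dimethyl-4-oxo-4H-pyran-2-yl)pentan-3-yl acetate
Conditions: Ac2O, pyridine, DMAP (cat.), CH2Cl2, 23 °C
Reagents that add atoms: acetic anhydride, CC(=O)OC(C)=O
Why: DMAP-catalysed acylation of the secondary alcohol (Steglich-type acyl transfer) fixes the C21 acetate early, and the ester is inert to all later acidic, silylating and Lewis acidic steps; no stereocenter is touched.

Step 5
Reactants: 8 (2S,3S)-2-(6-ethyl-3,5-dimethyl-4-oxo-4H-pyran-2-yl)pentan-3-yl acetate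
Product: 9 (2S,3S)-2-[(6Z)-6-ethylidene-3,5-dimethyl-4-(triethylsilyloxy)-6H-pyran-2-yl]pentan-3-yl acetate
Conditions: Et3SiOTf, Et3N, CH2Cl2, −78 to 0 °C; pentane, filter
Reagents that add atoms: triethylsilyl trifluoromethanesulfonate, CC[Si](CC)(CC)OS(=O)(=O)C(F)(F)F
Why: Soft enolisation, in which O-silylation gives a 4-silyloxypyrylium triflate whose ethyl CH2 is deprotonated by Et3N (anhydrobase formation of a 2-alkylpyrylium salt) in preference to the hindered C20 methine, whose loss would build a strained tetrasubstituted exocyclic alkene, while the acetate, which would not survive a lithium amide, is untouched; Z geometry as in step 2 and no stereocenter affected.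

Step 6
Reactants: 9 (2S,3S)-2-[(6Z)-6-ethylidene-3,5-dimethyl-4-(triethylsilyloxy)-6H-pyran-2-yl]pentan-3-yl acetate; 10 (2E)-3-ethoxy-2-methylprop-2-enal
Product: 12 (2S,3S)-2-{3,5-dimethyl-6-[(2S,3E)-4-methyl-5-oxopent-3-en-2-yl]-4-oxo-4H-pyran-2-yl}pentan-3-yl acetate, via silyl ether adduct 11 (not isolated)
Conditions: catalyst A (3 mol%), toluene, −60 °C; then 1 M HCl, THF, 0 °C
Reagents that add atoms: water, O
Why: Proposed new method: second use of the step 3 reaction, in which the same catalyst enantiomer brings the same face of the Z-ethylidene group of 9 onto the Re face of the O-silylated 3-ethoxymethacrolein carbonyl so that C14 is set as S by catalyst control alone (the C13 carbinol is transient and the remote C20 and C21 centers exert no bias), after which dilute acid hydrolyses the enol ether and eliminates the β-silyloxy group to the conjugated E-enal, the classical 3-alkoxyacrolein formyl-olefination; the closest known reaction types are the imidodiphosphorimidate-catalysed Mukaiyama aldol reaction and the 1,2-addition of organometallic reagents to 3-alkoxyacroleins followed by acid rearrangement.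

Step 7
Reactants: 5 propanal
Product: 13 triethyl[(1Z)-prop-1-en-1-yloxy]silane
Conditions: Et3SiOTf, Et3N, Et2O, 0 °C; distil
Reagents that add atoms: triethylsilyl trifluoromethanesulfonate, CC[Si](CC)(CC)OS(=O)(=O)C(F)(F)F
Why: Silyl triflate/amine enol silylation of an aldehyde (soft enolisation), which gives mainly the Z enol silane, purified by distillation; no stereocenter is formed.

Step 8
Reactants: 12 (2S,3S)-2-{3,5-dimethyl-6-[(2S,3E)-4-methyl-5-oxopent-3-en-2-yl]-4-oxo-4H-pyran-2-yl}pentan-3-yl acetate; 13 triethyl[(1Z)-prop-1-en-1-yloxy]silane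
Product: 14 (2S,3S)-2-{6-[(2S,3E,5R,6S)-4,6-dimethyl-7-oxo-5-(triethylsilyloxy)hept-3-en-2-yl]-3,5-dimethyl-4-oxo-4H-pyran-2-yl}pentan-3-yl acetate
Conditions: catalyst B (3 mol%), toluene, −40 °C
Reagents that add atoms: none
Why: Silylium-based asymmetric counteranion-directed Mukaiyama aldol reaction of a propanal enol silane, known with simple aldehydes to stop after one aldolisation and to give anti adducts with a suitably confined imidodiphosphorimidate, here applied to an α-methyl enal, where the catalyst directs 1,2-attack on the Re face of the enal carbonyl and sets C10 (S in 14) and C11 (R) anti to each other with the silyl group ending on O11, C14 being too remote to interfere.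

Step 9
Reactants: 14 (2S,3S)-2-{6-[(2S,3E,5R,6S)-4,6-dimethyl-7-oxo-5-(triethylsilyloxy)hept-3-en-2-yl]-3,5-dimethyl-4-oxo-4H-pyran-2-yl}pentan-3-yl acetate; 4 triethyl{[(2Z)-6-ethyl-2-ethylidene-3,5-dimethyl-2H-pyran-4-yl]oxy}silane
Product: 16 (2S,3S)-2-{6-[(2S,3E,5R,6R,7R,8R)-8-(6-ethyl-3,5-dimethyl-4-oxo-4H-pyran-2-yl)-5,7-dihydroxy-4,6-dimethylnon-3-en-2-yl]-3,5-dimethyl-4-oxo-4H-pyran-2-yl}pentan-3-yl acetate, via C11 triethylsilyl ether 15 (not isolated)
Conditions: 4 (2 equiv), BF3·OEt2 (3 equiv), CH2Cl2, −78 °C; then HF·pyridine, THF, 0 °C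
Reagents that add atoms: none
Why: BF3-mediated vinylogous Mukaiyama aldol addition through an open transition state, in which the 2,3-anti α-methyl-β-silyloxy aldehyde has reinforcing Felkin–Anh and 1,3-anti (polar model) preferences that set C9 (R, syn to the C10 methyl and anti to O11), the Z-dienol silane keeps the aldehyde chain away from the neighbouring ring methyl and so gives the anti C8–C9 relation (8R), and HF·pyridine then cleaves the allylic silyl ether.

Step 10
Reactants: 16 (2S,3S)-2-{6-[(2S,3E,5R,6R,7R,8R)-8-(6-ethyl-3,5-dimethyl-4-oxo-4H-pyran-2-yl)-5,7-dihydroxy-4,6-dimethylnon-3-en-2-yl]-3,5-dimethyl-4-oxo-4H-pyran-2-yl}pentan-3-yl acetate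
Product: 17 (2S,3S)-2-{6-[(2S,3E,5R,6R,7R,8R)-8-(6-ethyl-3,5-dimethyl-4-oxo-4H-pyran-2-yl)-4,6-dimethyl-5,7-bis(propanoyloxy)non-3-en-2-yl]-3,5-dimethyl-4-oxo-4H-pyran-2-yl}pentan-3-yl acetate
Conditions: (EtCO)2O, DMAP, pyridine, CH2Cl2, 23 °C
Reagents that add atoms: propanoic anhydride, CCC(=O)OC(=O)CC
Why: DMAP-catalysed (Steglich-type) acylation of both secondary hydroxyl groups gives the target; no stereocenter is touched.

## Compound list

1 | pentan-3-one | CCC(=O)CC | starting material
2 | propanoic acid | CCC(=O)O | starting material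
3 | 2,6-diethyl-3,5-dimethyl-4H-pyran-4-one | CCc1oc(CC)c(C)c(=O)c1C | intermediate
4 | triethyl{[(2Z)-6-ethyl-2-ethylidene-3,5-dimethyl-2H-pyran-4-yl]oxy}silane | C/C=C1\OC(CC)=C(C)C(O[Si](CC)(CC)CC)=C1C | intermediate
5 | propanal | CCC=O | starting material
6 | 2-ethyl-3,5-dimethyl-6-[(2S,3S)-3-(triethylsilyloxy)pentan-2-yl]-4H-pyran-4-one | CCc1oc([C@@H](C)[C@H](CC)O[Si](CC)(CC)CC)c(C)c(=O)c1C | intermediate
7 | 2-ethyl-6-[(2S,3S)-3-hydroxypentan-2-yl]-3,5-dimethyl-4H-pyran-4-one | CCc1oc([C@@H](C)[C@H](CC)O)c(C)c(=O)c1C | intermediate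
8 | (2S,3S)-2-(6-ethyl-3,5-dimethyl-4-oxo-4H-pyran-2-yl)pentan-3-yl acetate | CCc1oc([C@@H](C)[C@H](CC)OC(C)=O)c(C)c(=O)c1C | intermediate
9 | (2S,3S)-2-[(6Z)-6-ethylidene-3,5-dimethyl-4-(triethylsilyloxy)-6H-pyran-2-yl]pentan-3-yl acetate | C/C=C1\OC([C@@H](C)[C@H](CC)OC(C)=O)=C(C)C(O[Si](CC)(CC)CC)=C1C | intermediate
10 | (2E)-3-ethoxy-2-methylprop-2-enal (3-ethoxymethacrolein) | CCO/C=C(\C)C=O | starting material
11 | (2S,3S)-2-{6-[(2S,3R,4E)-5-ethoxy-4-methyl-3-(triethylsilyloxy)pent-4-en-2-yl]-3,5-dimethyl-4-oxo-4H-pyran-2-yl}pentan-3-yl acetate | CCO/C=C(C)/[C@H](O[Si](CC)(CC)CC)[C@H](C)c1oc([C@@H](C)[C@H](CC)OC(C)=O)c(C)c(=O)c1C | intermediate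
12 | (2S,3S)-2-{3,5-dimethyl-6-[(2S,3E)-4-methyl-5-oxopent-3-en-2-yl]-4-oxo-4H-pyran-2-yl}pentan-3-yl acetate | O=C/C(C)=C/[C@H](C)c1oc([C@@H](C)[C@H](CC)OC(C)=O)c(C)c(=O)c1C | intermediate
13 | triethyl[(1Z)-prop-1-en-1-yloxy]silane | C/C=C\O[Si](CC)(CC)CC | intermediate
14 | (2S,3S)-2-{6-[(2S,3E,5R,6S)-4,6-dimethyl-7-oxo-5-(triethylsilyloxy)hept-3-en-2-yl]-3,5-dimethyl-4-oxo-4H-pyran-2-yl}pentan-3-yl acetate | O=C[C@@H](C)[C@@H](O[Si](CC)(CC)CC)/C(C)=C/[C@H](C)c1oc([C@@H](C)[C@H](CC)OC(C)=O)c(C)c(=O)c1C | intermediate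
15 | (2S,3S)-2-{6-[(2S,3E,5R,6R,7R,8R)-8-(6-ethyl-3,5-dimethyl-4-oxo-4H-pyran-2-yl)-7-hydroxy-4,6-dimethyl-5-(triethylsilyloxy)non-3-en-2-yl]-3,5-dimethyl-4-oxo-4H-pyran-2-yl}pentan-3-yl acetate | O[C@H]([C@@H](C)[C@@H](O[Si](CC)(CC)CC)/C(C)=C/[C@H](C)c1oc([C@@H](C)[C@H](CC)OC(C)=O)c(C)c(=O)c1C)[C@@H](C)c1oc(CC)c(C)c(=O)c1C | intermediate
16 | (2S,3S)-2-{6-[(2S,3E,5R,6R,7R,8R)-8-(6-ethyl-3,5-dimethyl-4-oxo-4H-pyran-2-yl)-5,7-dihydroxy-4,6-dimethylnon-3-en-2-yl]-3,5-dimethyl-4-oxo-4H-pyran-2-yl}pentan-3-yl acetate | O[C@H]([C@@H](C)[C@@H](O)/C(C)=C/[C@H](C)c1oc([C@@H](C)[C@H](CC)OC(C)=O)c(C)c(=O)c1C)[C@@H](C)c1oc(CC)c(C)c(=O)c1C | intermediate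
17 | (2S,3S)-2-{6-[(2S,3E,5R,6R,7R,8R)-8-(6-ethyl-3,5-dimethyl-4-oxo-4H-pyran-2-yl)-4,6-dimethyl-5,7-bis(propanoyloxy)non-3-en-2-yl]-3,5-dimethyl-4-oxo-4H-pyran-2-yl}pentan-3-yl acetate (CNP0295731.1) | CCC(=O)O[C@H]([C@@H](C)[C@@H](OC(=O)CC)/C(C)=C/[C@H](C)c1oc([C@@H](C)[C@H](CC)OC(C)=O)c(C)c(=O)c1C)[C@@H](C)c1oc(CC)c(C)c(=O)c1C | target

## Step count and risks

Total step count: 10. Longest linear sequence: 9 (steps 1 to 6, then 8, 9 and 10; step 7 is a one-step side branch).

The three steps most likely to fail: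

**Step 6 (new reaction, C14).** C14 is set only by the catalyst's control of the dienol silane face, with no help from the substrate. The adduct 11 is a vinylogous acetal that can ionise and take up a second molecule of 9. The basic pyranone holds the silyl cation as a 4-silyloxypyrylium ion pair, which may slow turnover.

Fallback, known chemistry, setting out from 7 and coming back at 12: the alcohol 7 is converted to its dianion (alkoxide plus lateral dienolate at the ethyl CH2) with 2.2 equiv of LiN(iPr)2 in THF at −78 °C. This adds 1,2 to 3-ethoxymethacrolein 10 to give the diol adduct 6-[(4E)-5-ethoxy-3-hydroxy-4-methylpent-4-en-2-yl]-2-[(2S,3S)-3-hydroxypentan-2-yl]-3,5-dimethyl-4H-pyran-4-one F5. Dilute HCl rearranges it, with loss of ethanol, to the hydroxy enal (2E)-4-{6-[(2S,3S)-3-hydroxypentan-2-yl]-3,5-dimethyl-4-oxo-4H-pyran-2-yl}-2-methylpent-2-enal F6, about 1:1 at C14. Acetylation (Ac2O, pyridine) gives 12 together with its C14 epimer (2S,3S)-2-{3,5-dimethyl-6-[(2R,3E)-4-methyl-5-oxopent-3-en-2-yl]-4-oxo-4H-pyran-2-yl}pentan-3-yl acetate F7. The two are separated by preparative HPLC; F7 is re-equilibrated at its vinylogously acidic C14–H with DBU and recycled. This fallback gives no control at C14 and relies on the separation.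

**Step 3 (new reaction, C20 and C21).** Turnover depends on the 4-silyloxypyrylium ion pair being able to silylate propanal, and the anti preference of the open transition state is a prediction.

Fallback, known chemistry, setting out from 5 and coming back at 7: L-proline-catalysed self-aldol of propanal 5 (DMF, 4 °C, enamine catalysis) gives (2S,3S)-3-hydroxy-2-methylpentanal F1. Silylation (Et3SiCl, imidazole) gives (2S,3S)-2-methyl-3-(triethylsilyloxy)pentanal F2. The dianion of commercial 4-methylheptane-3,5-dione (NaH, then n-BuLi, THF) adds at its terminal CH2 to give (8R,9S)-7-hydroxy-4,6,8-trimethyl-9-(triethylsilyloxy)undecane-3,5-dione F3, a mixture at the centers that are destroyed next. Dess–Martin periodinane gives the triketone (8S,9S)-4,6,8-trimethyl-9-(triethylsilyloxy)undecane-3,5,7-trione F4. Cyclodehydration with p-TsOH in CH2Cl2 closes ring B to give 6, and 1 M HCl in THF then frees 7. The main risk is epimerisation of C20 next to the ketone in F4, so the cyclisation is kept cold and short.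

**Step 8 (known catalysis on a new kind of acceptor).** The enal is α-branched and carries a basic pyranone that competes for the silyl cation. The C14–H of 12 is vinylogously acidic, and 14 can lose silanol to a dienal on silica.

Fallback, known chemistry, setting out from 12 and coming back at 14: propanal 5 is added by syringe pump to 12 and L-proline (20 mol%) in DMF at 4 °C (direct enamine cross-aldol, anti-selective). This gives (2S,3S)-2-{6-[(2S,3E,5R,6S)-5-hydroxy-4,6-dimethyl-7-oxohept-3-en-2-yl]-3,5-dimethyl-4-oxo-4H-pyran-2-yl}pentan-3-yl acetate F8, which is silylated (Et3SiCl, imidazole, CH2Cl2) to 14.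

## Further compounds

F1 | step 3 | (2S,3S)-3-hydroxy-2-methylpentanal | O=C[C@@H](C)[C@H](CC)O
F2 | step 3 | (2S,3S)-2-methyl-3-(triethylsilyloxy)pentanal | O=C[C@@H](C)[C@H](CC)O[Si](CC)(CC)CC
F3 | step 3 | (8R,9S)-7-hydroxy-4,6,8-trimethyl-9-(triethylsilyloxy)undecane-3,5-dione | CCC(=O)C(C)C(=O)C(C)C(O)[C@@H](C)[C@H](CC)O[Si](CC)(CC)CC
F4 | step 3 | (8S,9S)-4,6,8-trimethyl-9-(triethylsilyloxy)undecane-3,5,7-trione | CCC(=O)C(C)C(=O)C(C)C(=O)[C@@H](C)[C@H](CC)O[Si](CC)(CC)CC
F5 | step 6 | 6-[(4E)-5-ethoxy-3-hydroxy-4-methylpent-4-en-2-yl]-2-[(2S,3S)-3-hydroxypentan-2-yl]-3,5-dimethyl-4H-pyran-4-one | CCO/C=C(C)/C(O)C(C)c1oc([C@@H](C)[C@H](CC)O)c(C)c(=O)c1C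
F6 | step 6 | (2E)-4-{6-[(2S,3S)-3-hydroxypentan-2-yl]-3,5-dimethyl-4-oxo-4H-pyran-2-yl}-2-methylpent-2-enal | O=C/C(C)=C/C(C)c1oc([C@@H](C)[C@H](CC)O)c(C)c(=O)c1C
F7 | step 6 | (2S,3S)-2-{3,5-dimethyl-6-[(2R,3E)-4-methyl-5-oxopent-3-en-2-yl]-4-oxo-4H-pyran-2-yl}pentan-3-yl acetate | O=C/C(C)=C/[C@@H](C)c1oc([C@@H](C)[C@H](CC)OC(C)=O)c(C)c(=O)c1C
F8 | step 8 | (2S,3S)-2-{6-[(2S,3E,5R,6S)-5-hydroxy-4,6-dimethyl-7-oxohept-3-en-2-yl]-3,5-dimethyl-4-oxo-4H-pyran-2-yl}pentan-3-yl acetate | O=C[C@@H](C)[C@@H](O)/C(C)=C/[C@H](C)c1oc([C@@H](C)[C@H](CC)OC(C)=O)c(C)c(=O)c1C
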